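**Plan**

1. Retrosynthesis: the three silyl ethers come off last. Ring C is cut at O1–C2 and at C4–C4a, giving a ring-A bromophenol and a ring-B (E)-N-methoxy-N-methylacrylamide. The acrylamide is cut at C2=C3 (olefination of a chromene aldehyde), and the ring-A side chain at its carbinol carbon (double methyl addition to a lactone).
2. Enabling feature: O1 and C4a are ortho neighbours on the phloroglucinol ring A (an O,C-dinucleophile). C2–C3–C4 is a cinnamoyl dielectrophile with a hard acyl carbon C4 and a benzylic C2 conjugated to the oxygenated ring B.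
3. O1 and the C8 side chain begin as the lactone of a 3,4-dihydrocoumarin. Opening with MeMgBr frees exactly one phenol (O1) and builds the tertiary carbinol, so ring C can only close to the 8-substituted flavanone.
4. Forward order: ring-A piece (hydrogenation, silylation, bromination, lactone opening); pyran ring on resorcinol (chromanone, chromene), formylation, silylation, olefination; union and ring C closure in one flask; desilylation.
5. Stereochemistry: the single stereocentre C2 (S) is set in the ring C closure by a cinchona amine–thiourea catalyst and kept by a non-basic final desilylation.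

Key step: step 10

Remark: the SMILES is read as the 2S flavanone (O1 > ring-B carbon > C3 > H), and this configuration is carried through every chiral structure below.

**Route**

Step 1
Reactants: 1 5,7-dihydroxycoumarin (5,7-dihydroxy-2H-chromen-2-one)
Product: 2 5,7-dihydroxychroman-2-one
Conditions: H2 (1 atm), 10% Pd/C, THF, rt
Reagents that add atoms: none
Why: Heterogeneous catalytic hydrogenation should saturate the conjugated C3=C4 bond of the coumarin and leave the arene and the lactone untouched at 1 atm.

Step 2
Reactants: 2 5,7-dihydroxychroman-2-one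
Product: 3 5,7-bis(tert-butyldimethylsilyloxy)chroman-2-one
Conditions: TBSOTf, 2,6-lutidine, CH2Cl2, −78 to 0 °C
Reagents that add atoms: tert-butyldimethylsilyl trifluoromethanesulfonate, CC(C)(C)[Si](C)(C)OS(=O)(=O)C(F)(F)F
Why: O-Silylation of both phenols with a silyl triflate and a hindered, non-nucleophilic base should proceed without opening the aryl lactone, as a nucleophilic catalyst might.

Step 3
Reactants: 3 5,7-bis(tert-butyldimethylsilyloxy)chroman-2-one
Product: 4 8-bromo-5,7-bis(tert-butyldimethylsilyloxy)chroman-2-one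
Conditions: NBS (1.0 equiv), CH2Cl2, −40 to 0 °C, dark
Reagents that add atoms: N-bromosuccinimide, O=C1CCC(=O)N1Br
Why: Electrophilic aromatic bromination should go to C8, which is ortho/para to both silyloxy groups and flanked on one side only by the small lactone oxygen, whereas C6 lies between two bulky silyl ethers.

Step 4
Reactants: 4 8-bromo-5,7-bis(tert-butyldimethylsilyloxy)chroman-2-one
Product: 6 2-bromo-3,5-bis(tert-butyldimethylsilyloxy)-6-(3-hydroxy-3-methylbutyl)phenol, via methyl ketone 5 (not isolated)
Conditions: MeMgBr (3.2 equiv), THF, −20 to 0 °C; aq. NH4Cl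
Reagents that add atoms: methylmagnesium bromide, C[Mg]Br
Why: Double Grignard addition to the aryl lactone should expel the phenoxide that becomes O1 and turn the ester carbon into the tertiary carbinol, while the aryl bromide and the aryl silyl ethers are inert to MeMgBr at or below 0 °C.

Step 5
Reactants: 7 resorcinol; 8 3-methylbut-2-enoic acid
Product: 9 7-hydroxy-2,2-dimethylchroman-4-one
Conditions: P2O5, MeSO3H, 70 °C
Reagents that add atoms: none
Why: Friedel–Crafts acylation para to one hydroxyl followed by oxa-Michael closure of the other hydroxyl onto the enone should give the 7-hydroxychromanone, since acylation between the two hydroxyls is disfavoured.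

Step 6
Reactants: 9 7-hydroxy-2,2-dimethylchroman-4-one
Product: 11 2,2-dimethyl-2H-chromen-7-ol, via chromanol 10 (not isolated)
Conditions: LiAlH4, THF, 0 °C to reflux; aq. HCl work-up; then TsOH·H2O (cat.), PhMe, 60 °C, dilute
Reagents that add atoms: none
Why: Hydride reduction of the aryl ketone and acid-catalysed dehydration of the resulting para-hydroxybenzylic alcohol should give the conjugated 2H-chromene.

Step 7
Reactants: 11 2,2-dimethyl-2H-chromen-7-ol
Product: 13 7-hydroxy-2,2-dimethyl-2H-chromene-6-carbaldehyde, via benzylic alcohol 12 (not isolated)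
Conditions: MgCl2, Et3N, (CH2O)n, MeCN, reflux; aq. HCl
Reagents that add atoms: paraformaldehyde (as formaldehyde), C=O
Why: In the Casnati–Skattebøl ortho-formylation the aryloxymagnesium chelate delivers formaldehyde to an ortho carbon and a second formaldehyde oxidises the benzylic alkoxide by hydride transfer; C6 (para to the ring oxygen, unhindered) should be preferred over C8, which lies between the two oxygens.

Step 8
Reactants: 13 7-hydroxy-2,2-dimethyl-2H-chromene-6-carbaldehyde
Product: 14 7-(tert-butyldimethylsilyloxy)-2,2-dimethyl-2H-chromene-6-carbaldehyde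
Conditions: TBSCl, imidazole, DMF, rt
Reagents that add atoms: tert-butyldimethylsilyl chloride, CC(C)(C)[Si](C)(C)Cl
Why: Standard imidazole-promoted silylation should cap the phenol so that no coumarin can form in the olefination and no second acidic proton is present in the union.

Step 9
Reactants: 14 7-(tert-butyldimethylsilyloxy)-2,2-dimethyl-2H-chromene-6-carbaldehyde; 15 diethyl [2-(methoxy(methyl)amino)-2-oxoethyl]phosphonate
Product: 16 (E)-3-[7-(tert-butyldimethylsilyloxy)-2,2-dimethyl-2H-chromen-6-yl]-N-methoxy-N-methylprop-2-enamide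
Conditions: NaH, THF, 0 °C to rt
Reagents that add atoms: none
Why: The Horner–Wadsworth–Emmons reaction of a stabilised phosphonate with an aryl aldehyde should give the E-configured unsaturated amide directly.

Step 10
Reactants: 6 2-bromo-3,5-bis(tert-butyldimethylsilyloxy)-6-(3-hydroxy-3-methylbutyl)phenol; 16 (E)-3-[7-(tert-butyldimethylsilyloxy)-2,2-dimethyl-2H-chromen-6-yl]-N-methoxy-N-methylprop-2-enamide
Product: 19 (2S)-5,7-bis(tert-butyldimethylsilyloxy)-2-[7-(tert-butyldimethylsilyloxy)-2,2-dimethyl-2H-chromen-6-yl]-8-(3-hydroxy-3-methylbutyl)chroman-4-one, via trilithio arene 17 (not isolated), via chalcone 18 (not isolated)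
Conditions: MeLi (2.0 equiv), Et2O–THF, −78 °C; t-BuLi (2.0 equiv), −78 °C, short; 16, −78 to −40 °C; AcOH; aq. NaHCO3 wash, solvent changed to PhMe; quinidine- or quinine-derived amine–thiourea (N-[3,5-bis(trifluoromethyl)phenyl]thiourea of the 9-amino-9-deoxy-epi-alkaloid, 10 mol%, pseudo-enantiomer giving 2S), PhMe, −20 °C
Reagents that add atoms: none
Why: Bromine–lithium exchange on the dilithium salt of 6 gives the ortho-lithiated phenoxide 17, whose carbanion at the future C4a adds 1,2 to the N-methoxy-N-methylamide 16; the chelated adduct survives until the acid quench and then releases the 2'-hydroxychalcone 18, which forms C4–C4a (closest known reaction type: Weinreb ketone synthesis with an ortho-lithiated phenoxide). In the same flask the tertiary amine of the cinchona thiourea takes the proton of the 2'-OH while the thiourea hydrogen-bonds the enone carbonyl, and the phenoxide oxygen adds to C2 in an oxa-Michael reaction that forms O1–C2 (closest known reaction type: amine–thiourea-catalysed cyclisation of 2'-hydroxychalcones to flavanones). Ring C closes in the 6-endo-trig mode. The new stereocentre C2 is controlled by the catalyst, which should deliver O1 to the Si face of the β-carbon to give 2S (the pseudo-enantiomer that shows this sense in a trial is taken), and −20 °C with only a weak base keeps the closure under kinetic control. The step needs regioselectivity between closure to the 8-alkyl and the 6-alkyl flavanone, and the substrate secures it because the only free phenol of 18 is the former lactone oxygen next to the side chain, both other ring-A oxygens being silylated. It also needs 1,2- over 1,4-addition and no attack on the tertiary alkoxide, which the hard aryllithium, the amide acceptor and the inertness of the lithium alkoxide provide.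

Step 11
Reactants: 19 (2S)-5,7-bis(tert-butyldimethylsilyloxy)-2-[7-(tert-butyldimethylsilyloxy)-2,2-dimethyl-2H-chromen-6-yl]-8-(3-hydroxy-3-methylbutyl)chroman-4-one
Product: 20 (2S)-5,7-dihydroxy-2-(7-hydroxy-2,2-dimethyl-2H-chromen-6-yl)-8-(3-hydroxy-3-methylbutyl)chroman-4-one (CNP0423488.1)
Conditions: KHF2, MeOH, rt to 40 °C
Reagents that add atoms: none
Why: Fluoride-mediated cleavage of the three phenolic silyl ethers under weakly acidic, non-basic conditions should avoid retro-oxa-Michael opening at C2 and leave the tertiary alcohol and the chromene intact.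

**Compound list**

1 | 5,7-dihydroxycoumarin (5,7-dihydroxy-2H-chromen-2-one) | O=C1C=Cc2c(O)cc(O)cc2O1 | starting material
2 | 5,7-dihydroxychroman-2-one | O=C1CCc2c(O)cc(O)cc2O1 | intermediate
3 | 5,7-bis(tert-butyldimethylsilyloxy)chroman-2-one | O=C1CCc2c(O[Si](C)(C)C(C)(C)C)cc(O[Si](C)(C)C(C)(C)C)cc2O1 | intermediate
4 | 8-bromo-5,7-bis(tert-butyldimethylsilyloxy)chroman-2-one | O=C1CCc2c(O[Si](C)(C)C(C)(C)C)cc(O[Si](C)(C)C(C)(C)C)c(Br)c2O1 | intermediate
5 | 4-[3-bromo-4,6-bis(tert-butyldimethylsilyloxy)-2-hydroxyphenyl]butan-2-one (formed as its bromomagnesium phenoxide) | CC(=O)CCc1c(O)c(Br)c(O[Si](C)(C)C(C)(C)C)cc1O[Si](C)(C)C(C)(C)C | intermediate (not isolated)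
6 | 2-bromo-3,5-bis(tert-butyldimethylsilyloxy)-6-(3-hydroxy-3-methylbutyl)phenol | CC(C)(O)CCc1c(O)c(Br)c(O[Si](C)(C)C(C)(C)C)cc1O[Si](C)(C)C(C)(C)C | intermediate
7 | resorcinol | Oc1cccc(O)c1 | starting material
8 | 3-methylbut-2-enoic acid | CC(C)=CC(=O)O | starting material
9 | 7-hydroxy-2,2-dimethylchroman-4-one | CC1(C)CC(=O)c2ccc(O)cc2O1 | intermediate
10 | 2,2-dimethylchroman-4,7-diol (racemic) | CC1(C)CC(O)c2ccc(O)cc2O1 | intermediate (not isolated)
11 | 2,2-dimethyl-2H-chromen-7-ol | CC1(C)C=Cc2ccc(O)cc2O1 | intermediate
12 | 6-(hydroxymethyl)-2,2-dimethyl-2H-chromen-7-ol | OCc1cc2C=CC(C)(C)Oc2cc1O | intermediate (not isolated)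
13 | 7-hydroxy-2,2-dimethyl-2H-chromene-6-carbaldehyde | O=Cc1cc2C=CC(C)(C)Oc2cc1O | intermediate
14 | 7-(tert-butyldimethylsilyloxy)-2,2-dimethyl-2H-chromene-6-carbaldehyde | O=Cc1cc2C=CC(C)(C)Oc2cc1O[Si](C)(C)C(C)(C)C | intermediate
15 | diethyl [2-(methoxy(methyl)amino)-2-oxoethyl]phosphonate | CCOP(=O)(OCC)CC(=O)N(C)OC | starting material
16 | (E)-3-[7-(tert-butyldimethylsilyloxy)-2,2-dimethyl-2H-chromen-6-yl]-N-methoxy-N-methylprop-2-enamide | CON(C)C(=O)/C=C/c1cc2C=CC(C)(C)Oc2cc1O[Si](C)(C)C(C)(C)C | intermediate
17 | trilithium salt of 6 after bromine–lithium exchange (2-lithio phenoxide with lithium tertiary alkoxide) | [Li]OC(C)(C)CCc1c(O[Li])c([Li])c(O[Si](C)(C)C(C)(C)C)cc1O[Si](C)(C)C(C)(C)C | intermediate (not isolated)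
18 | (E)-1-[4,6-bis(tert-butyldimethylsilyloxy)-2-hydroxy-3-(3-hydroxy-3-methylbutyl)phenyl]-3-[7-(tert-butyldimethylsilyloxy)-2,2-dimethyl-2H-chromen-6-yl]prop-2-en-1-one | CC(C)(O)CCc1c(O)c(C(=O)/C=C/c2cc3C=CC(C)(C)Oc3cc2O[Si](C)(C)C(C)(C)C)c(O[Si](C)(C)C(C)(C)C)cc1O[Si](C)(C)C(C)(C)C | intermediate (not isolated)
19 | (2S)-5,7-bis(tert-butyldimethylsilyloxy)-2-[7-(tert-butyldimethylsilyloxy)-2,2-dimethyl-2H-chromen-6-yl]-8-(3-hydroxy-3-methylbutyl)chroman-4-one | CC(C)(O)CCc1c(O[Si](C)(C)C(C)(C)C)cc(O[Si](C)(C)C(C)(C)C)c2c1O[C@H](c1cc3c(cc1O[Si](C)(C)C(C)(C)C)OC(C)(C)C=C3)CC2=O | intermediate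
20 | (2S)-5,7-dihydroxy-2-(7-hydroxy-2,2-dimethyl-2H-chromen-6-yl)-8-(3-hydroxy-3-methylbutyl)chroman-4-one | CC(C)(O)CCc1c(O)cc(O)c2c1O[C@H](c1cc3c(cc1O)OC(C)(C)C=C3)CC2=O | target

**Totals and risks**

Total step count: 11. Longest linear sequence: 7 steps (steps 5, 6, 7, 8, 9, 10, 11).

Steps most likely to fail:

Step 10. The ring closure may show insufficient facial selectivity, or the enantiomeric purity may erode through reversible ring opening under the amine catalyst. The fallback replaces asymmetric catalysis by kinetic resolution. It sets out from 6 and 16: the same lithiation and acylation give chalcone 18, which is closed without a chiral catalyst (NaOAc, EtOH, 60 °C) to the racemic protected flavanone F1. Asymmetric transfer hydrogenation with RuCl(p-cymene)[(R,R)-TsDPEN] in HCO2H/Et3N is expected, by analogy with aryl ketone reductions, to reduce the 2R enantiomer faster to the (2R,4R)-cis-flavan-4-ol F2, which is removed by chromatography. The unreacted 2S ketone is 19, where the route is rejoined.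

Step 3. Positional control in the electrophilic substitution may be lost, with bromine entering at C6 or twice. The fallback reverses the order of lactone opening and halogenation so that a free phenol, not steric shielding, directs the halogen. It sets out from 3: MeMgBr opens the lactone through the transient methyl ketone F3 to the debrominated phenol 3,5-bis(tert-butyldimethylsilyloxy)-2-(3-hydroxy-3-methylbutyl)phenol F4. Amine-catalysed ortho-bromination (NBS, cat. i-Pr2NH, CH2Cl2, −78 °C), in which the brominating agent is held by hydrogen bonding to the phenol, then gives 6, where the route is rejoined.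

Step 7. The chelate-delivered formylation may go to C8 between the two ring oxygens, or the chromene may oligomerise with formaldehyde. The fallback swaps the order of protection and formylation and uses an electrophilic substitution governed by the para-directing ring oxygen and the bulk of the silyl ether. It sets out from 11: silylation (TBSCl, imidazole, DMF) gives tert-butyl[(2,2-dimethyl-2H-chromen-7-yl)oxy]dimethylsilane F5. Vilsmeier–Haack formylation (POCl3, DMF, 0 °C to rt; aq. NaOAc) through the iminium chloride F6 should place the aldehyde at C6 and give 14 directly, where the route is rejoined; compound 13 and step 8 are bypassed.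

**Further compounds**

F1 | step 10 | racemic 5,7-bis(tert-butyldimethylsilyloxy)-2-[7-(tert-butyldimethylsilyloxy)-2,2-dimethyl-2H-chromen-6-yl]-8-(3-hydroxy-3-methylbutyl)chroman-4-one | CC(C)(O)CCc1c(O[Si](C)(C)C(C)(C)C)cc(O[Si](C)(C)C(C)(C)C)c2c1OC(c1cc3c(cc1O[Si](C)(C)C(C)(C)C)OC(C)(C)C=C3)CC2=O
F2 | step 10 | (2R,4R)-5,7-bis(tert-butyldimethylsilyloxy)-2-[7-(tert-butyldimethylsilyloxy)-2,2-dimethyl-2H-chromen-6-yl]-8-(3-hydroxy-3-methylbutyl)chroman-4-ol (cis) | CC(C)(O)CCc1c(O[Si](C)(C)C(C)(C)C)cc(O[Si](C)(C)C(C)(C)C)c2c1O[C@@H](c1cc3c(cc1O[Si](C)(C)C(C)(C)C)OC(C)(C)C=C3)C[C@H]2O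
F3 | step 3 | 4-[2,4-bis(tert-butyldimethylsilyloxy)-6-hydroxyphenyl]butan-2-one (transient) | CC(=O)CCc1c(O)cc(O[Si](C)(C)C(C)(C)C)cc1O[Si](C)(C)C(C)(C)C
F4 | step 3 | 3,5-bis(tert-butyldimethylsilyloxy)-2-(3-hydroxy-3-methylbutyl)phenol | CC(C)(O)CCc1c(O)cc(O[Si](C)(C)C(C)(C)C)cc1O[Si](C)(C)C(C)(C)C
F5 | step 7 | tert-butyl[(2,2-dimethyl-2H-chromen-7-yl)oxy]dimethylsilane | CC1(C)C=Cc2ccc(O[Si](C)(C)C(C)(C)C)cc2O1
F6 | step 7 | N-{[7-(tert-butyldimethylsilyloxy)-2,2-dimethyl-2H-chromen-6-yl]methylidene}-N-methylmethanaminium chloride | C[N+](C)=Cc1cc2C=CC(C)(C)Oc2cc1O[Si](C)(C)C(C)(C)C.[Cl-]
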